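**Strategy.** The route rests on cutting the bond between the cage ketone carbon and the hydroxylated bridgehead carbon, i.e. the tertiary α-ketol that spans the bicyclo[2.2.2]octene ring. A triazolylidene carbene turns the aldehyde on the prenylated ether carbon of the tetrahydrofuran ring into an acyl anion that adds to the cyclohexenone carbonyl, closing the bicyclooctenone and fixing the bridgehead carbinol in one operation. The precursor is a cis-fused tetrahydrofuran–cyclohexenone keto aldehyde, made by phenol dearomatisation and a hydrogen-atom-transfer radical closure. Afterwards the derived hydroxy acid is joined to a hydroxychromenequinone by acylation and oxa-Michael spiroketalisation.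

Key step: step 12

Remark: the spiro ketal carbon and the neighbouring prenylated methine can equilibrate (ring opening, enolisation); the route assumes the target diastereomer is the one favoured at equilibrium.

**Step 1**
Reactants: 1 4-bromo-3-(hydroxymethyl)phenol
Product: 2 bis-TBS ether of 1
Conditions: TBSCl (2.4 equiv), imidazole (5 equiv), DMF, 0 °C to rt
Reagents that add atoms: tert-butyldimethylsilyl chloride, CC(C)(C)[Si](C)(C)Cl
Why: Imidazole-promoted silyl ether formation caps both hydroxyls, and the aryl silyl ether can later be removed in the presence of the benzylic one.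

**Step 2**
Reactants: 2 bis-TBS aryl bromide; 3 dimethyl oxalate
Product: 5 methyl 2-[4-(TBS-oxy)-2-(TBS-oxymethyl)phenyl]-2-oxoacetate, via aryllithium 4 (not isolated)
Conditions: n-BuLi (1.05 equiv), THF, −78 °C; cannulated into 3 (3 equiv), THF, −78 °C; aq. NH4Cl
Reagents that add atoms: none
Why: Bromine–lithium exchange and acylation of the aryllithium by excess oxalate diester (inverse addition) stops at the keto ester because the chelated tetrahedral adduct persists until quench, and the low temperature keeps the benzylic silyl group from migrating to carbon.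

**Step 3**
Reactants: 5 aryl keto ester; 6 allyltributylstannane
Product: 7 methyl (2R)-2-[4-(TBS-oxy)-2-(TBS-oxymethyl)phenyl]-2-hydroxypent-4-enoate
Conditions: 6 (1.5 equiv), In(OTf)3 (10 mol%), C2-symmetric chiral N,N′-dioxide bis(2,6-diisopropylanilide) ligand from pipecolic acid (10 mol%, the enantiomer that gives the R alcohol), CH2Cl2, 0 °C
Reagents that add atoms: none
Why: Catalytic enantioselective allylation of an aryl α-keto ester with an allylstannane: the 1,2-dicarbonyl binds the chiral indium complex in a bidentate way, so the ligand decides which ketone face is attacked and sets the R tertiary carbinol.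

**Step 4**
Reactants: 7 tertiary hydroxy ester; 8 2-methoxypropene
Product: 9 2-methoxyprop-2-yl (mixed ketal) ether of 7
Conditions: 8 (5 equiv), PPTS (5 mol%), CH2Cl2, 0 °C; Et3N quench
Reagents that add atoms: none
Why: Acid-catalysed addition of the tertiary alcohol to the enol ether (mixed-ketal formation) masks the carbinol, so that it cannot fragment after dearomatisation, and already carries the carbon of the future ring CMe2 group.

**Step 5**
Reactants: 9 mixed ketal
Product: 10 phenol methyl (2R)-2-[4-hydroxy-2-(TBS-oxymethyl)phenyl]-2-[(2-methoxypropan-2-yl)oxy]pent-4-enoate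
Conditions: K2CO3 (0.3 equiv), MeOH, 0 °C to rt
Reagents that add atoms: none
Why: Chemoselective desilylation: carbonate in methanol cleaves the aryl silyl ether much faster than the alkyl one because phenoxide is the better leaving group, and the ketal and ester are stable to it.

**Step 6**
Reactants: 10 phenol
Product: 11 para-quinol methyl (2R)-2-[(1S)-1-hydroxy-4-oxo-2-(TBS-oxymethyl)cyclohexa-2,5-dien-1-yl]-2-[(2-methoxypropan-2-yl)oxy]pent-4-enoate
Conditions: PhI(OAc)2 (1.2 equiv), NaHCO3 (3 equiv), MeCN/H2O 2:1, 0 °C
Reagents that add atoms: water, O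
Why: Oxidative dearomatisation of a para-alkylphenol to the para-quinol; the quinol centre should be set by 1,2-induction in a Felkin–Anh arrangement (ketal oxygen anti to the incoming water, allyl beside the ortho hydrogen, flat ester beside the silyloxymethyl arm), and a minor epimer would be removed by chromatography.

**Step 7**
Reactants: 11 para-quinol
Product: 12 methyl (2R)-2-[(1S)-4-oxo-2-(TBS-oxymethyl)-1-(triethylsilyloxy)cyclohexa-2,5-dien-1-yl]-2-(prop-1-en-2-yloxy)pent-4-enoate
Conditions: TESOTf (3 equiv), Et3N (6 equiv), CH2Cl2, −78 to 0 °C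
Reagents that add atoms: triethylsilyl trifluoromethanesulfonate, CC[Si](CC)(CC)OS(=O)(=O)C(F)(F)F
Why: The silyl triflate–amine pair silylates the tertiary quinol hydroxyl and, by silylating the ketal methoxy oxygen, causes loss of methoxysilane and deprotonation of the oxocarbenium ion (ketal-to-enol-ether elimination) to give the isopropenyl ether; no stereocentre is touched.

**Step 8**
Reactants: 12 isopropenyl ether dienone
Product: 13 cis-fused bicyclic keto ester methyl (1R,3aS,7aS)-1-allyl-7-(TBS-oxymethyl)-3,3-dimethyl-5-oxo-7a-(triethylsilyloxy)-1,3,3a,4,5,7a-hexahydro-2-benzofuran-1-carboxylate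
Conditions: Fe(acac)3 (30 mol%), Ph(i-PrO)SiH2 (2 equiv), THF/i-PrOH 10:1, rt, degassed
Reagents that add atoms: none
Why: Mukaiyama-type hydrogen-atom transfer to the electron-rich enol ether gives a tertiary α-alkoxy radical that closes 5-exo-trig on the unsubstituted β-carbon of the dienone (Giese-type radical conjugate addition, then reduction and protonation); the short tether forces the cis ring fusion and so sets the ring-fusion methine, while the monosubstituted allyl group is a much poorer hydrogen-atom acceptor and radical trap.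

**Step 9**
Reactants: 13 allyl keto ester; 14 2-methyl-2-butene
Product: 15 prenyl keto ester (3-methylbut-2-enyl in place of allyl)
Conditions: 14 (50 equiv), second-generation Grubbs catalyst (H2IMes)(PCy3)Cl2Ru=CHPh (5 mol%), CH2Cl2, 40 °C
Reagents that add atoms: none
Why: Olefin cross-metathesis of a terminal alkene with excess 2-methyl-2-butene is the standard allyl-to-prenyl conversion, and the trisubstituted enone and the silyl ethers do not take part.

**Step 10**
Reactants: 15 prenyl keto ester
Product: 16 diol (C1 hydroxymethyl and C5 allylic carbinol as an epimer mixture)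
Conditions: i-Bu2AlH (5 equiv), CH2Cl2, −78 to 0 °C; aq. potassium sodium tartrate (KNaC4H4O6)
Reagents that add atoms: none
Why: Hydride reduction takes the neopentyl ester to the primary alcohol and the enone to the allylic alcohol by 1,2-addition; the new carbinol centre is irrelevant because the next step re-oxidises it.

**Step 11**
Reactants: 16 diol
Product: 17 keto aldehyde (1R,3aS,7aS)-7-(TBS-oxymethyl)-3,3-dimethyl-1-(3-methylbut-2-enyl)-5-oxo-7a-(triethylsilyloxy)-1,3,3a,4,5,7a-hexahydro-2-benzofuran-1-carbaldehyde
Conditions: Dess–Martin periodinane (3 equiv), CH2Cl2, 0 °C to rt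
Reagents that add atoms: none
Why: Dess–Martin oxidation converts the allylic secondary and the neopentyl primary alcohol together, restoring the enone and giving the non-enolisable aldehyde without touching the silyl ethers.

**Step 12**
Reactants: 17 keto aldehyde
Product: 19 caged α-ketol (3R)-8-(TBS-oxymethyl)-1-hydroxy-5,5-dimethyl-3-(3-methylbut-2-enyl)-7-(triethylsilyloxy)-4-oxatricyclo[4.3.1.0(3,7)]dec-8-en-2-one, via Breslow intermediate 18 (not isolated)
Conditions: 2-(pentafluorophenyl)-6,7-dihydro-5H-pyrrolo[2,1-c][1,2,4]triazol-2-ium tetrafluoroborate (20 mol%), i-Pr2NEt (20 mol%), toluene (0.02 M), 40 °C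
Reagents that add atoms: none
Why: The free carbene adds to the non-enolisable aldehyde and proton transfer gives the hydroxy-enamine 18, whose nucleophilic carbon attacks the ring ketone in a 1,2-fashion; proton transfer and loss of the carbene release the tertiary α-ketol. The closest known reaction type is the carbene-catalysed intramolecular crossed aldehyde–ketone benzoin reaction that gives cyclic tertiary α-ketols. The new six-membered ring (aldehyde carbon, its quaternary carrier, the silyloxy ring-fusion carbon and three ring carbons ending at the ketone carbon) closes 6-exo-trig on the C=O and completes the bicyclo[2.2.2]octenone. The new carbinol stereocentre is dictated by the existing centres, because the cis-fused tetrahydrofuran holds the formyl group on the concave face above the cyclohexenone and only one ketone face can be reached. The step needs ketone 1,2-addition rather than conjugate (Stetter) addition or intermolecular benzoin: the enone β-carbon would require a four-membered ring, the α-carbon is not electrophilic because its neighbour carries a silyloxymethyl group and not an ester, and the neopentyl aldehyde is too hindered to dimerise.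

**Step 13**
Reactants: 19 caged α-ketol
Product: 20 triol (3R)-1,7-dihydroxy-8-(hydroxymethyl)-5,5-dimethyl-3-(3-methylbut-2-enyl)-4-oxatricyclo[4.3.1.0(3,7)]dec-8-en-2-one
Conditions: HF·pyridine, pyridine, THF, 0 °C to rt
Reagents that add atoms: none
Why: Buffered fluoride desilylation removes the primary TBS and the tertiary TES ether without base, which avoids retro-aldol cleavage and α-ketol rearrangement.

**Step 14**
Reactants: 20 triol
Product: 21 enal (8-carbaldehyde)
Conditions: MnO2 (20 equiv), CH2Cl2, rt
Reagents that add atoms: none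
Why: Allylic oxidation with MnO2 takes only the primary allylic alcohol and leaves the two tertiary hydroxyls.

**Step 15**
Reactants: 21 enal
Product: 22 hydroxy acid (8-carboxylic acid)
Conditions: NaClO2 (3 equiv), NaH2PO4 (4 equiv), 2-methyl-2-butene 14 (20 equiv), t-BuOH/H2O 4:1, 0 °C to rt
Reagents that add atoms: sodium chlorite, [Na+].[O-]Cl=O
Why: Pinnick oxidation converts the enal into the enoic acid under buffered conditions, with 2-methyl-2-butene trapping hypochlorous acid so that the prenyl group and ring alkene survive.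

**Step 16**
Reactants: 23 phloroglucinol; 24 3-methylbut-2-enal
Product: 26 2,2-dimethyl-2H-chromene-5,7-diol, via dienone 25 (not isolated)
Conditions: 23 (3 equiv), 24 (1 equiv), pyridine, 110 °C
Reagents that add atoms: none
Why: Knoevenagel-type condensation at a ring carbon of the triphenol gives a dienone that undergoes oxa-6π electrocyclisation to the chromene, and the symmetry of phloroglucinol makes the regiochemistry unambiguous.

**Step 17**
Reactants: 26 chromenediol
Product: 27 7-hydroxy-2,2-dimethyl-2H-chromene-5,8-dione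
Conditions: (KSO3)2NO (2.5 equiv), KH2PO4 buffer, acetone/H2O, 0 °C to rt
Reagents that add atoms: potassium nitrosodisulfonate, [K+].[K+].[O-]S(=O)(=O)N([O])S(=O)(=O)[O-]
Why: Teuber oxidation attacks the free position para to the C5 hydroxyl and gives the para-quinone, with the C7 hydroxyl remaining as the vinylogous acid.

**Step 18**
Reactants: 27 hydroxyquinone; 28 prenyl bromide
Product: 29 7-hydroxy-2,2-dimethyl-6-(3-methylbut-2-enyl)-2H-chromene-5,8-dione
Conditions: LiH (1.1 equiv), DMSO, rt; then 28 (1.5 equiv), 45 °C
Reagents that add atoms: none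
Why: C-alkylation of the lithium salt of a 2-hydroxy-1,4-quinone with an allylic bromide (lapachol-type alkylation) occurs at the only nucleophilic ring carbon, and the lithium counter-ion in DMSO favours carbon over oxygen attack.

**Step 19**
Reactants: 22 hydroxy acid; 29 prenylated hydroxyquinone
Product: 31 target CNP0222516.1, via acyloxyquinone 30 (not isolated)
Conditions: EDC·HCl (1.5 equiv), DMAP (0.2 equiv), CH2Cl2, 0 °C to rt; then CSA (0.3 equiv), rt
Reagents that add atoms: none
Why: Proposed new method: Steglich-type acylation of the vinylogous-acid hydroxyl of 29 gives the 7-acyloxyquinone 30, which places the bridgehead tertiary hydroxyl beside the quinone carbon bearing the acyloxy group; acid-promoted 6-exo-trig oxa-Michael addition to that carbon and ketonisation then give the spiro 1,3-dioxan-4-one. The closest known reaction types are intramolecular oxa-Michael additions to β-oxygenated enones that form spiroketals and the acid-catalysed formation of 1,3-dioxan-4-ones from β-hydroxy acids and carbonyl compounds. The spiro carbon and the adjacent methine form reversibly and should settle with the prenyl group trans to the bulky cage ether oxygen; which face of the quinone carbon is favoured is not secured by the substrate.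

**Compound list**

1 | 4-bromo-3-(hydroxymethyl)phenol | OCc1cc(O)ccc1Br | starting material
2 | tert-butyl{[2-bromo-5-(tert-butyldimethylsilyloxy)phenyl]methoxy}dimethylsilane | CC(C)(C)[Si](C)(C)OCc1cc(O[Si](C)(C)C(C)(C)C)ccc1Br | intermediate
3 | dimethyl oxalate | COC(=O)C(=O)OC | starting material
4 | {4-(tert-butyldimethylsilyloxy)-2-[(tert-butyldimethylsilyloxy)methyl]phenyl}lithium | [Li]c1ccc(O[Si](C)(C)C(C)(C)C)cc1CO[Si](C)(C)C(C)(C)C | intermediate
5 | methyl 2-{4-(tert-butyldimethylsilyloxy)-2-[(tert-butyldimethylsilyloxy)methyl]phenyl}-2-oxoacetate | COC(=O)C(=O)c1ccc(O[Si](C)(C)C(C)(C)C)cc1CO[Si](C)(C)C(C)(C)C | intermediate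
6 | allyltributylstannane | C=CC[Sn](CCCC)(CCCC)CCCC | starting material
7 | methyl (2R)-2-{4-(tert-butyldimethylsilyloxy)-2-[(tert-butyldimethylsilyloxy)methyl]phenyl}-2-hydroxypent-4-enoate | O[C@@](CC=C)(C(=O)OC)c1ccc(O[Si](C)(C)C(C)(C)C)cc1CO[Si](C)(C)C(C)(C)C | intermediate
8 | 2-methoxypropene | COC(C)=C | starting material
9 | methyl (2R)-2-{4-(tert-butyldimethylsilyloxy)-2-[(tert-butyldimethylsilyloxy)methyl]phenyl}-2-[(2-methoxypropan-2-yl)oxy]pent-4-enoate | COC(C)(C)O[C@@](CC=C)(C(=O)OC)c1ccc(O[Si](C)(C)C(C)(C)C)cc1CO[Si](C)(C)C(C)(C)C | intermediate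
10 | methyl (2R)-2-{2-[(tert-butyldimethylsilyloxy)methyl]-4-hydroxyphenyl}-2-[(2-methoxypropan-2-yl)oxy]pent-4-enoate | COC(C)(C)O[C@@](CC=C)(C(=O)OC)c1ccc(O)cc1CO[Si](C)(C)C(C)(C)C | intermediate
11 | methyl (2R)-2-{(1S)-2-[(tert-butyldimethylsilyloxy)methyl]-1-hydroxy-4-oxocyclohexa-2,5-dien-1-yl}-2-[(2-methoxypropan-2-yl)oxy]pent-4-enoate | CC(C)(C)[Si](C)(C)OCC1=CC(=O)C=C[C@@]1(O)[C@@](CC=C)(OC(C)(C)OC)C(=O)OC | intermediate
12 | methyl (2R)-2-{(1S)-2-[(tert-butyldimethylsilyloxy)methyl]-4-oxo-1-(triethylsilyloxy)cyclohexa-2,5-dien-1-yl}-2-(prop-1-en-2-yloxy)pent-4-enoate | CC(C)(C)[Si](C)(C)OCC1=CC(=O)C=C[C@@]1(O[Si](CC)(CC)CC)[C@@](CC=C)(OC(C)=C)C(=O)OC | intermediate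
13 | methyl (1R,3aS,7aS)-7-[(tert-butyldimethylsilyloxy)methyl]-3,3-dimethyl-5-oxo-1-(prop-2-en-1-yl)-7a-(triethylsilyloxy)-1,3,3a,4,5,7a-hexahydro-2-benzofuran-1-carboxylate (cis ring fusion; ester trans and allyl cis to the 7a-silyloxy group on the furan ring) | CC(C)(C)[Si](C)(C)OCC1=CC(=O)C[C@H]4C(C)(C)O[C@@](CC=C)(C(=O)OC)[C@@]14O[Si](CC)(CC)CC | intermediate
14 | 2-methyl-2-butene | CC=C(C)C | starting material
15 | methyl (1R,3aS,7aS)-7-[(tert-butyldimethylsilyloxy)methyl]-3,3-dimethyl-1-(3-methylbut-2-en-1-yl)-5-oxo-7a-(triethylsilyloxy)-1,3,3a,4,5,7a-hexahydro-2-benzofuran-1-carboxylate | CC(C)(C)[Si](C)(C)OCC1=CC(=O)C[C@H]4C(C)(C)O[C@@](CC=C(C)C)(C(=O)OC)[C@@]14O[Si](CC)(CC)CC | intermediate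
16 | {7-[(tert-butyldimethylsilyloxy)methyl]-5-hydroxy-3,3-dimethyl-1-(3-methylbut-2-en-1-yl)-7a-(triethylsilyloxy)-1,3,3a,4,5,7a-hexahydro-2-benzofuran-1-yl}methanol (C1, C3a, C7a as in 15; C5 carbinol as epimer mixture) | CC(C)(C)[Si](C)(C)OCC1=CC(O)C[C@H]4C(C)(C)O[C@@](CC=C(C)C)(CO)[C@@]14O[Si](CC)(CC)CC | intermediate
17 | (1R,3aS,7aS)-7-[(tert-butyldimethylsilyloxy)methyl]-3,3-dimethyl-1-(3-methylbut-2-en-1-yl)-5-oxo-7a-(triethylsilyloxy)-1,3,3a,4,5,7a-hexahydro-2-benzofuran-1-carbaldehyde (formyl cis to C7 and trans to the 7a-silyloxy group) | CC(C)(C)[Si](C)(C)OCC1=CC(=O)C[C@H]4C(C)(C)O[C@@](CC=C(C)C)(C=O)[C@@]14O[Si](CC)(CC)CC | intermediate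
18 | Breslow intermediate: hydroxy-enamine from the formyl carbon of 17 and C3 of 2-(pentafluorophenyl)-6,7-dihydro-5H-pyrrolo[2,1-c][1,2,4]triazol-3-ylidene | CC(C)(C)[Si](C)(C)OCC1=CC(=O)C[C@H]4C(C)(C)O[C@@](CC=C(C)C)(C(O)=C5N(c6c(F)c(F)c(F)c(F)c6F)N=C7CCCN57)[C@@]14O[Si](CC)(CC)CC | intermediate
19 | (3R)-8-[(tert-butyldimethylsilyloxy)methyl]-1-hydroxy-5,5-dimethyl-3-(3-methylbut-2-en-1-yl)-7-(triethylsilyloxy)-4-oxatricyclo[4.3.1.0(3,7)]dec-8-en-2-one (the cage fixes the other centres) | CC(C)(C)[Si](C)(C)OCC1=C[C@]3(O)C[C@H]4C(C)(C)O[C@@](CC=C(C)C)(C3=O)[C@@]14O[Si](CC)(CC)CC | intermediate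
20 | (3R)-1,7-dihydroxy-8-(hydroxymethyl)-5,5-dimethyl-3-(3-methylbut-2-en-1-yl)-4-oxatricyclo[4.3.1.0(3,7)]dec-8-en-2-one | OCC1=C[C@]3(O)C[C@H]4C(C)(C)O[C@@](CC=C(C)C)(C3=O)[C@@]14O | intermediate
21 | (3R)-1,7-dihydroxy-5,5-dimethyl-3-(3-methylbut-2-en-1-yl)-2-oxo-4-oxatricyclo[4.3.1.0(3,7)]dec-8-ene-8-carbaldehyde | O=CC1=C[C@]3(O)C[C@H]4C(C)(C)O[C@@](CC=C(C)C)(C3=O)[C@@]14O | intermediate
22 | (3R)-1,7-dihydroxy-5,5-dimethyl-3-(3-methylbut-2-en-1-yl)-2-oxo-4-oxatricyclo[4.3.1.0(3,7)]dec-8-ene-8-carboxylic acid | OC(=O)C1=C[C@]3(O)C[C@H]4C(C)(C)O[C@@](CC=C(C)C)(C3=O)[C@@]14O | intermediate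
23 | phloroglucinol (benzene-1,3,5-triol) | Oc1cc(O)cc(O)c1 | starting material
24 | 3-methylbut-2-enal | CC(C)=CC=O | starting material
25 | 3,5-dihydroxy-6-(3-methylbut-2-en-1-ylidene)cyclohexa-2,4-dien-1-one | CC(C)=CC=C1C(=O)C=C(O)C=C1O | intermediate
26 | 2,2-dimethyl-2H-chromene-5,7-diol | CC1(C)C=Cc2c(O)cc(O)cc2O1 | intermediate
27 | 7-hydroxy-2,2-dimethyl-2H-chromene-5,8-dione | CC1(C)C=CC2=C(O1)C(=O)C(O)=CC2=O | intermediate
28 | 1-bromo-3-methylbut-2-ene (prenyl bromide) | CC(C)=CCBr | starting material
29 | 7-hydroxy-2,2-dimethyl-6-(3-methylbut-2-en-1-yl)-2H-chromene-5,8-dione | CC(C)=CCC1=C(O)C(=O)C2=C(C=CC(C)(C)O2)C1=O | intermediate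
30 | 2,2-dimethyl-6-(3-methylbut-2-en-1-yl)-5,8-dioxo-5,8-dihydro-2H-chromen-7-yl ester of acid 22 | CC(C)=CCC1=C(OC(=O)C5=C[C@]3(O)C[C@H]4C(C)(C)O[C@@](CC=C(C)C)(C3=O)[C@@]54O)C(=O)C2=C(C=CC(C)(C)O2)C1=O | intermediate
31 | target CNP0222516.1: spiro 1,3-dioxan-4-one joining the carboxyl and C7 oxygen of cage acid 22 to C7 of the 6-prenyl-2,2-dimethylchromene-5,8-dione unit (prenyl on the methine trans to the cage ether oxygen; methine on the side of the prenylated cage carbon) | CC(C)=CC[C@H]1C(=O)C2=C(OC(C)(C)C=C2)C(=O)[C@@]12OC(=O)C1=C[C@]3(O)C[C@H]4C(C)(C)O[C@@](CC=C(C)C)(C3=O)[C@@]14O2 | target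

**Totals.** Total step count: 19. Longest linear sequence: 16 steps (steps 1–15, then step 19); steps 16–18 make the quinone partner.

**Steps most likely to fail**

Step 19. The ring closure may stall at the acyloxyquinone, the tetrahedral adduct may lose the carboxylate again (opening to the alkoxyquinone acid), or the hydroxyl may add to the wrong face of the quinone carbon and give the spiro epimer. The fallback sets out from 29 and 22 and comes back at 31. Quinone 29 would be O-methylated with trimethylsilyldiazomethane to the 7-methoxyquinone F1, and acid 22 persilylated with N,O-bis(trimethylsilyl)acetamide to the tris(trimethylsilyl) derivative F2. F1 and F2 would then be joined with catalytic TMSOTf in CH2Cl2 at −78 to −20 °C, followed by dilute aqueous acid to remove the remaining silyl ether. This is the known silyl-triflate-catalysed acetal exchange that turns silylated β-hydroxy acids into 1,3-dioxan-4-ones, applied to the vinylogous ester as the enol-ether partner. It avoids base altogether and runs under reversible conditions, so the spiro centre is under thermodynamic control.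

Step 12. The neopentyl aldehyde may be too hindered to form the hydroxy-enamine, or the strained adduct may revert by retro-benzoin. The fallback sets out from 17 and comes back at 19. Samarium diiodide (SmI2, THF/t-BuOH, −78 °C) would effect a ketyl–carbonyl pinacol cyclisation across the same two carbons to give the caged 1,2-diol F3. Parikh–Doering oxidation (SO3·pyridine, DMSO, Et3N) of its secondary hydroxyl would then deliver α-ketol 19.

Step 6. Water may attack the dearomatised ring with poor facial selectivity, or the ketal methoxy oxygen may capture the intermediate in place of water. The fallback sets out from the reaction mixture of step 6 and comes back at 10. The quinol epimers would be separated by chromatography, and the unwanted quinol epimer F4 returned to phenol 10 by reductive re-aromatisation with aluminium amalgam (Al(Hg), wet THF). Selectivity is thus replaced by separation and recycling.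

**Further compounds**

F1 | step 19 | 7-methoxy-2,2-dimethyl-6-(3-methylbut-2-en-1-yl)-2H-chromene-5,8-dione | CC(C)=CCC1=C(OC)C(=O)C2=C(C=CC(C)(C)O2)C1=O
F2 | step 19 | trimethylsilyl ester bis(trimethylsilyl) ether of acid 22 | C[Si](C)(C)OC(=O)C1=C[C@]3(O[Si](C)(C)C)C[C@H]4C(C)(C)O[C@@](CC=C(C)C)(C3=O)[C@@]14O[Si](C)(C)C
F3 | step 12 | caged 1,2-diol: 2-hydroxy analogue of 19 (secondary carbinol of either configuration) | CC(C)(C)[Si](C)(C)OCC1=C[C@]3(O)C[C@H]4C(C)(C)O[C@@](CC=C(C)C)(C3O)[C@@]14O[Si](CC)(CC)CC
F4 | step 6 | quinol epimer of 11 (1R at the quinol carbon) | CC(C)(C)[Si](C)(C)OCC1=CC(=O)C=C[C@]1(O)[C@@](CC=C)(OC(C)(C)OC)C(=O)OC
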